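**Target as spectator.** Target was what I read in the delta, epsilon and alpha runs, and the bench rule for it says that target charged at the start just rides along. The gamma flask, charged like delta plus 36.0 mM of target, should then end at that charge plus what delta had made by 22 min.

| flask | starting material | reagent | free catalyst | target | time |
|---|---|---|---|---|---|
| delta | 120 mM | 96.0 mM | 12.0 mM |  |  |
| epsilon | 72.0 mM | 48.0 mM | 12.0 mM |  |  |
| alpha | 120 mM | 96.0 mM | 18.0 mM |  |  |
| gamma | 120 mM | 96.0 mM | 12.0 mM | 36.0 mM | 22 min |

| run | time / min | [target] / mM |
|---|---|---|
| delta run | 1.3 | 2.7 |
| delta run | 3.8 | 10.5 |
| delta run | 7.3 | 21.3 |
| delta run | 11 | 31.5 |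
| delta run | 16 | 44.9 |
| delta run | 22 | 57.8 |
| epsilon run | 1.3 | 2.2 |
| epsilon run | 3.8 | 7.0 |
| epsilon run | 7.3 | 14.6 |
| epsilon run | 11 | 21.8 |
| epsilon run | 16 | 29.4 |
| epsilon run | 22 | 37.9 |
| alpha run | 1.3 | 4.1 |
| alpha run | 3.8 | 15.1 |
| alpha run | 7.3 | 30.1 |
| alpha run | 11 | 44.7 |
| alpha run | 16 | 61.0 |
| alpha run | 22 | 77.8 |

(scatter of a reading: 0.4 mM)

* how the opening rate goes with [free catalyst] round the charge of the delta run: the exponent of the rate at two percent of starting material gone to target
* the epsilon run starts with 48.0 mM less of starting material and of reagent than the delta run, and with no target. Compared where both hold the same amount of starting material, once fifteen percent of what the epsilon run was charged with has turned into target, is the epsilon run faster, slower or alike (within a tenth)?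
* target in the gamma run at 22 min, as a share of the starting material charged

- Overall: starting material + reagent -> target, with free catalyst as catalyst.
- Constant volume, constant temperature.
- Bound and free are read together.
- "The second partner" is reagent.
- An order is taken over about fifteen percent of the charge, up and down.
- A share of target counts the target that was charged too.

**Zero of scale.** The epsilon and delta runs test that rule. At 48.0 mM of target, delta held by the overall equation about 72.0 mM of starting material and 48.0 mM of reagent, bound forms counted, which is the charge of epsilon, with the same catalyst charge. The two runs therefore differ in the target present and in the past of the catalyst. Epsilon, between its first and third readings, gave 2.07 mM min⁻¹. Delta, over its last two readings, the nearest window to that composition, gave 2.15 mM min⁻¹. Their quotient, 0.961, is my memory ratio: the rate of epsilon over the rate of delta at equal composition, the same-excess comparison. Its zero case is one, a flask that shows no product inhibition and no catalyst loss. Delta's rate carries a scatter of about 0.0943 mM min⁻¹, so my reading stands at one within its scatter.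

**Its border.** With a ratio of one, I reckoned gamma at 78.2% of the starting material charged. The test, however, spans only 48.0 mM of target. Gamma's charge is 0.750 of that span, so it starts inside, but its reckoned end of 93.8 mM is about twice the span. I committed to the sum, knowing that late gamma lay beyond what the test had shown.

**The forecast.** The forecast gave an order of 0.9, alike and 77%. It read the ratio as 0.93, “so they are alike, with at most slight product inhibition or catalyst loss”. Its share stands below my reckoning.

**The result.** The flask gave an order of 0.85, alike and 78.5%.

    free catalyst + starting material → catalyst-substrate complex (6.300 M⁻¹ min⁻¹)
    catalyst-substrate complex + reagent → loaded catalyst (69.00 M⁻¹ min⁻¹)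
    loaded catalyst → target + free catalyst (8.160 min⁻¹)
    starting material + reagent ⇌ idle substrate-reagent adduct, settled at all times (43.80 M⁻¹)

**Memory and adduct.** Gamma made 58.2 mM by 22 min, beside the 57.8 mM read in delta, the sum I had reckoned from my memory ratio of 0.961. Target enters no step of the scheme as a reactant. What held gamma down was the joining of starting material and reagent to the idle substrate-reagent adduct. That joining did not set the rate of epsilon over delta at equal starting material, which stood at 1.0 with it and 1.0 without it. Without that joining, target in gamma, the charged target counted, came to 102% of the starting material charged instead of 78.5%.

(The data come from a simulation with constants of no real substance; noise was put on by code.)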